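**Retrosynthetic overview**
1. 16 ⇒ 15: cut O–C15. Ring D (the 2,3-dihydrofuran) closes last, by oxidative addition of the 16-OH to the 13-vinyl group.
2. 15 ⇒ 11: no ring change. The 6-oxo group, 7β-OH and 5β-H come from the 7-ketone by dehydrogenation, reduction, α-epoxidation and a C6→C5 hydride shift.
3. 11 ⇒ 10: cut O9–C13. Ring C (the oxolane) forms when the 9α-OH traps a C13–C15 allyl cation equivalent (π-allylpalladium from a 13,16-epoxy-14-ene), as in the biosynthesis of 9,13-epoxylabd-14-ene.
4. 10 ⇒ 3: the 8α,9α-diol comes from α-face dihydroxylation of an 8-en-7-one. C16 is oxidised as its chloride, and C14–C15 are returned as a vinyl Grignard reagent.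
5. 3 ⇒ sclareol 1, which supplies rings A and B. Ring order: A/B (bought) → C → D.

Assumption: the SMILES is read literally, so H-5 is cis to CH3-20 (5β-H, A/B cis), with 7β-OH, 8α-OAc (CH3-17 β), 9α-O (C11 β), 10β-CH3 and 13S; labdane numbering is used throughout.

Step 1
Reactants: 1 (−)-sclareol, (13R)-labd-14-ene-8α,13-diol
Product: 2 8α-hydroxy-14,15-dinorlabdan-13-one
Conditions: KMnO4 (4 equiv), acetone/H2O, 0 °C → rt
Reagents that add atoms: none
Why: Permanganate cleavage of the tertiary vinyl carbinol (C=C cleavage, then oxidative decarboxylation of the α-hydroxy acid) removes C14 and C15 and leaves the methyl ketone, while C5, C8, C9 and C10 of sclareol are untouched.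

Step 2
Reactants: 2 8α-hydroxy-14,15-dinorlabdan-13-one
Product: 3 14,15-dinorlabd-8(9)-en-13-one (5α-H, 10β-CH3)
Conditions: p-TsOH·H2O (10 mol %), toluene, reflux, Dean–Stark
Reagents that add atoms: none
Why: Acid-catalysed E1 dehydration under equilibrating conditions funnels the C8 cation to the most substituted (Zaitsev) 8(9)-alkene, erasing C8 and C9, which are set again in step 5.

Step 3
Reactants: 3 14,15-dinorlabd-8(9)-en-13-one
Product: 5 16-chloro-14,15-dinorlabd-8(9)-en-13-one, via lithium enolate 4 (not isolated)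
Conditions: LiN(iPr)2 (1.1 equiv), THF, −78 °C; N-chlorosuccinimide, −78 → −30 °C; H2O
Reagents that add atoms: N-chlorosuccinimide, O=C1CCC(=O)N1Cl
Why: Kinetic deprotonation of the methyl ketone at the less hindered CH3 followed by electrophilic enolate chlorination raises C16 to the alcohol oxidation level that the biosynthesis reaches by C16 hydroxylation.

Step 4
Reactants: 5 16-chloro-14,15-dinorlabd-8(9)-en-13-one
Product: 6 16-chloro-14,15-dinorlabd-8(9)-ene-7,13-dione
Conditions: CrO3 (12 equiv), 3,5-dimethylpyrazole (12 equiv), CH2Cl2, −20 °C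
Reagents that add atoms: chromium trioxide, O=[Cr](=O)=O
Why: Salmond allylic oxidation attacks the ring methylene C7, whose axial C–H is aligned with the alkene π system, in preference to side-chain C11 and the C17 methyl, and the chloroketone is inert to the oxidant.

Step 5
Reactants: 6 16-chloro-14,15-dinorlabd-8(9)-ene-7,13-dione
Product: 7 16-chloro-8α,9α-dihydroxy-14,15-dinorlabdane-7,13-dione
Conditions: K2OsO4·2H2O (5 mol %), NMO (2 equiv), citric acid (1.5 equiv), t-BuOH/H2O 1:1, 45 °C
Reagents that add atoms: N-methylmorpholine N-oxide, C[N+]1([O-])CCOCC1; water, O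
Why: Citric-acid-buffered Upjohn syn-dihydroxylation, the protocol for hindered electron-poor alkenes, occurs on the α face because the axial C20 methyl covers the β face, so 8α-OH and 9α-OH (C17 and C11 both β) are set together, and the buffer keeps N-methylmorpholine protonated so that it does not alkylate on the chloroketone.

Step 6
Reactants: 7 16-chloro-8α,9α-dihydroxy-14,15-dinorlabdane-7,13-dione
Product: 9 13,16-epoxy-8α,9α-dihydroxylabd-14-en-7-one (about 1:1 at C13), via chlorohydrin 8 (not isolated)
Conditions: CH2=CHMgBr (3.2 equiv), THF, −78 °C; H2O; crude, K2CO3, MeOH, 0 °C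
Reagents that add atoms: vinylmagnesium bromide, C=C[Mg]Br
Why: After two equivalents are spent on the hydroxyls, the unhindered chlorine-activated C13 ketone takes up the Grignard reagent far faster than the neopentyl C7 ketone, and mild base closes the tertiary chlorohydrin to the 2-alkyl-2-vinyloxirane (Grignard addition, then Williamson-type closure); C13 forms unselectively, which is harmless because step 8 is stereoconvergent.

Step 7
Reactants: 9 13,16-epoxy-8α,9α-dihydroxylabd-14-en-7-one
Product: 10 8α-acetoxy-13,16-epoxy-9α-hydroxylabd-14-en-7-one (about 1:1 at C13)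
Conditions: Ac2O (3 equiv), DMAP (0.3 equiv), Et3N, CH2Cl2, 35 °C
Reagents that add atoms: acetic anhydride, CC(=O)OC(C)=O
Why: DMAP-catalysed acetylation distinguishes the equatorial 8α-OH from the axial 9α-OH, which sits between two fully substituted carbons and resists acylation as forskolin-type 9α-alcohols do, so the final acetate is placed and the only competing nucleophile for step 8 is removed.

Step 8
Reactants: 10 8α-acetoxy-13,16-epoxy-9α-hydroxylabd-14-en-7-one
Product: 11 (13S)-8α-acetoxy-9α,13-epoxy-16-hydroxylabd-14-en-7-one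
Conditions: Pd2(dba)3·CHCl3 (2.5 mol %), (R,R)-DACH-phenyl Trost ligand (7.5 mol %), Et3B (5 mol %), CH2Cl2, rt
Reagents that add atoms: none
Why: Proposed new method: zerovalent palladium opens both C13 epimers of the vinyloxirane to one zwitterionic π-allyl complex, the laboratory counterpart of the C13–C15 allyl cation that the terpene synthase makes by diphosphate loss, the C16 alkoxide deprotonates the only free hydroxyl (9α-OH), and this closes the five-membered ring at the more substituted terminus C13 (5-exo, anti to palladium) while fast η3–η1–η3 face exchange through the unsubstituted C15 terminus lets the ligand pocket rather than the epoxide configuration fix C13 as S (sense assigned by analogy, the antipodal ligand giving the 13-epimer); the closest known reaction type is the Trost dynamic kinetic asymmetric addition of alcohols to 2-alkyl-2-vinyloxiranes, run here intramolecularly on a hindered tertiary alcohol.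

Step 9
Reactants: 11 (13S)-8α-acetoxy-9α,13-epoxy-16-hydroxylabd-14-en-7-one
Product: 12 (13S)-8α-acetoxy-9α,13-epoxy-7-oxolabda-5,14-dien-16-al
Conditions: IBX (4 equiv), DMSO, 75 °C
Reagents that add atoms: none
Why: IBX oxidises the primary 16-OH to a non-enolisable aldehyde and dehydrogenates the ketone through its only possible enol (towards C6) to the 5-en-7-one (Nicolaou IBX dehydrogenation), which makes C5 trigonal so that its configuration can be rewritten, while C8, C9, C10 and C13 carry no acidic hydrogen.

Step 10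
Reactants: 12 (13S)-8α-acetoxy-9α,13-epoxy-7-oxolabda-5,14-dien-16-al
Product: 13 (13S)-8α-acetoxy-9α,13-epoxylabda-5,14-diene-7β,16-diol
Conditions: NaBH4, CeCl3·7H2O, MeOH, −40 °C
Reagents that add atoms: none
Why: Luche 1,2-reduction returns the aldehyde to the 16-alcohol and reduces the enone from the α face, anti to the axial 8β-methyl beside the carbonyl, so the new C7 stereocentre is the equatorial 7β-alcohol, and the low temperature suppresses acetyl migration from O8.

Step 11
Reactants: 13 (13S)-8α-acetoxy-9α,13-epoxylabda-5,14-diene-7β,16-diol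
Product: 14 (13S)-8α-acetoxy-5α,6α:9α,13-diepoxylabd-14-ene-7β,16-diol
Conditions: dimethyldioxirane (1.1 equiv, acetone), CH2Cl2, −20 °C
Reagents that add atoms: dimethyldioxirane, CC1(C)OO1
Why: Sterically governed dioxirane epoxidation picks the electron-rich trisubstituted 5,6-alkene over the monosubstituted vinyl group and comes from the α face because the axial 4β- and 10β-methyls wall off the β face of C5, which sets the 5α,6α-epoxide and leaves H-6 on the β face.

Step 12
Reactants: 14 (13S)-8α-acetoxy-5α,6α:9α,13-diepoxylabd-14-ene-7β,16-diol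
Product: 15 (13S)-8α-acetoxy-9α,13-epoxy-7β,16-dihydroxy-5β-labd-14-en-6-one
Conditions: BF3·OEt2 (2.5 equiv), CH2Cl2, −78 °C, 10 min; Et3N
Reagents that add atoms: none
Why: In this Meinwald rearrangement BF3 breaks the tertiary C5–O bond of the α-epoxide and the β-hydrogen on C6 migrates to the β face of C5 as oxygen leaves from the α face, which creates the C6 ketone and the contra-steric 5β-H (A/B cis) in one stereospecific event, as steroidal 5α,6α-epoxides give 5β-6-ketones, and the short cold contact avoids enolisation and ionisation of the allylic ether.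

Step 13
Reactants: 15 (13S)-8α-acetoxy-9α,13-epoxy-7β,16-dihydroxy-5β-labd-14-en-6-one
Product: 16 (13S)-8α-acetoxy-9α,13:15,16-diepoxy-7β-hydroxy-5β-labd-14-en-6-one (target)
Conditions: Pd(OCOCF3)2 (10 mol %), pyridine (40 mol %), Na2CO3, MS 3 Å, O2 (1 atm), toluene, 60 °C
Reagents that add atoms: none
Why: Proposed new method: divalent palladium activates the terminal vinyl group, the neopentyl 16-OH can add only at C15 (5-endo, since the 4-exo mode would give an oxetane and a quaternary allylic carbon steers attack to the terminus as in aldehyde-selective Wacker oxidations), and the C14–Pd intermediate has β-hydrogens only on C15, so β-hydride elimination must give the C14=C15 enol ether while O2 reoxidises palladium, which copies the oxidative C16–O–C15 closure of the biosynthesis under buffered non-acidic conditions that neither open the vinylogous acetal to the furan nor enolise C5; the closest known reaction type is the aerobic Wacker-type oxidative cyclisation of alkenols.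

**Compound list**
1 | (−)-sclareol, (13R)-labd-14-ene-8α,13-diol | O[C@]1(C)CC[C@H]2C(C)(C)CCC[C@]2(C)[C@H]1CC[C@](C)(C=C)O | starting material
2 | 8α-hydroxy-14,15-dinorlabdan-13-one | O[C@]1(C)CC[C@H]2C(C)(C)CCC[C@]2(C)[C@H]1CCC(C)=O | intermediate
3 | 14,15-dinorlabd-8(9)-en-13-one | CC1=C(CCC(C)=O)[C@@]2(C)CCCC(C)(C)[C@@H]2CC1 | intermediate
4 | lithium C13(O)=C16 enolate of 3 | CC1=C(CCC(=C)[O-])[C@@]2(C)CCCC(C)(C)[C@@H]2CC1.[Li+] | intermediate
5 | 16-chloro-14,15-dinorlabd-8(9)-en-13-one | CC1=C(CCC(=O)CCl)[C@@]2(C)CCCC(C)(C)[C@@H]2CC1 | intermediate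
6 | 16-chloro-14,15-dinorlabd-8(9)-ene-7,13-dione | CC1=C(CCC(=O)CCl)[C@@]2(C)CCCC(C)(C)[C@@H]2CC1=O | intermediate
7 | 16-chloro-8α,9α-dihydroxy-14,15-dinorlabdane-7,13-dione | O[C@]1(C)C(=O)C[C@H]2C(C)(C)CCC[C@]2(C)[C@@]1(O)CCC(=O)CCl | intermediate
8 | 16-chloro-8α,9α,13-trihydroxylabd-14-en-7-one (both C13 epimers) | O[C@]1(C)C(=O)C[C@H]2C(C)(C)CCC[C@]2(C)[C@@]1(O)CCC(O)(CCl)C=C | intermediate
9 | 13,16-epoxy-8α,9α-dihydroxylabd-14-en-7-one (both C13 epimers) | O[C@]1(C)C(=O)C[C@H]2C(C)(C)CCC[C@]2(C)[C@@]1(O)CCC1(CO1)C=C | intermediate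
10 | 8α-acetoxy-13,16-epoxy-9α-hydroxylabd-14-en-7-one (both C13 epimers) | CC(=O)O[C@]1(C)C(=O)C[C@H]2C(C)(C)CCC[C@]2(C)[C@@]1(O)CCC1(CO1)C=C | intermediate
11 | (13S)-8α-acetoxy-9α,13-epoxy-16-hydroxylabd-14-en-7-one | CC(=O)O[C@]1(C)C(=O)C[C@H]2C(C)(C)CCC[C@]2(C)[C@@]12CC[C@@](CO)(C=C)O2 | intermediate
12 | (13S)-8α-acetoxy-9α,13-epoxy-7-oxolabda-5,14-dien-16-al | CC(=O)O[C@]1(C)C(=O)C=C2C(C)(C)CCC[C@]2(C)[C@@]12CC[C@@](C=O)(C=C)O2 | intermediate
13 | (13S)-8α-acetoxy-9α,13-epoxylabda-5,14-diene-7β,16-diol | CC(=O)O[C@]1(C)[C@@H](O)C=C2C(C)(C)CCC[C@]2(C)[C@@]12CC[C@@](CO)(C=C)O2 | intermediate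
14 | (13S)-8α-acetoxy-5α,6α:9α,13-diepoxylabd-14-ene-7β,16-diol | CC(=O)O[C@]1(C)[C@@H](O)[C@@H]3O[C@@]32C(C)(C)CCC[C@]2(C)[C@@]12CC[C@@](CO)(C=C)O2 | intermediate
15 | (13S)-8α-acetoxy-9α,13-epoxy-7β,16-dihydroxy-5β-labd-14-en-6-one | CC(=O)O[C@]1(C)[C@@H](O)C(=O)[C@@H]2C(C)(C)CCC[C@]2(C)[C@@]12CC[C@@](CO)(C=C)O2 | intermediate
16 | (13S)-8α-acetoxy-9α,13:15,16-diepoxy-7β-hydroxy-5β-labd-14-en-6-one | CC(=O)O[C@]1(C)[C@@H](O)C(=O)[C@@H]2C(C)(C)CCC[C@]2(C)[C@@]12CC[C@@]1(C=COC1)O2 | target

Total step count: 13. Longest linear sequence: 13 (fully linear from sclareol).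

**Steps most likely to fail**

**Step 8.** The very hindered 9α-OH may not intercept the π-allyl complex, so that dienol or enal isomers of the epoxide form instead, or the ligand may not control C13. The fallback sets out from 10 and uses a stereospecific cationic closure instead of a stereoconvergent one.
- The C13 epimers of 10 are separated by chromatography.
- The (13R)-epimer of 10 F1 is treated with camphorsulfonic acid (5 mol %) in CH2Cl2 at −40 °C.
- The 9α-OH then opens the epoxide at the tertiary allylic carbon (5-exo) with inversion, which returns to the route at 11.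
- The unwanted (13S)-epimer is re-equilibrated at C13 with Pd(PPh3)4 and recycled.

**Step 12.** Methyl migration from C4 or C10 to the C5 cation, or loss of H-6 to an enol that reprotonates from the α face, could replace the hydride shift. The fallback sets out from 12 and delivers the 5β-hydrogen by an allylic diazene retro-ene reaction.
- NaBH(OAc)3 reduces only the aldehyde, giving the 16-hydroxy-5-en-7-one F2.
- TsNHNH2 in warm ethanol gives the C7 tosylhydrazone F3.
- Catecholborane at −40 °C adds hydride to C7 from the α face. NaOAc·3H2O then releases the 7β-diazene, which transfers its hydrogen suprafacially to the β face of C5 and gives the 5β-labda-6,14-diene F4.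
- Dimethyldioxirane epoxidises the ring alkene anti to the allylic 8α-acetate, on the convex face, to give the 6β,7β-epoxide F5.
- DMSO with catalytic CF3SO3H, then Et3N, opens the epoxide at C6 from the α face and collapses in a Kornblum-type oxidation. This keeps the 7β-OH and returns to the route at 15.

**Step 13.** A 5-endo oxypalladation onto a terminal vinyl group has little precedent. Palladium could instead oxidise an alcohol, or act as a Lewis acid on the product. The fallback sets out from 15 and replaces palladium by electrophilic selenium.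
- PhSeCl and K2CO3 in CH2Cl2 at −78 °C effect a 5-endo selenoetherification, giving the 14-phenylselanyl-15,16-epoxide F6.
- One equivalent of mCPBA at −78 °C gives the selenoxide F7.
- On warming with iPr2NH, the selenoxide undergoes syn elimination. It can use only a C15 hydrogen because C13 is quaternary, and this returns to the route at 16.

**Further compounds**
F1 | step 8 | (13R)-8α-acetoxy-13,16-epoxy-9α-hydroxylabd-14-en-7-one | CC(=O)O[C@]1(C)C(=O)C[C@H]2C(C)(C)CCC[C@]2(C)[C@@]1(O)CC[C@]1(CO1)C=C
F2 | step 12 | (13S)-8α-acetoxy-9α,13-epoxy-16-hydroxylabda-5,14-dien-7-one | CC(=O)O[C@]1(C)C(=O)C=C2C(C)(C)CCC[C@]2(C)[C@@]12CC[C@@](CO)(C=C)O2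
F3 | step 12 | C7 tosylhydrazone of F2 | CC(=O)O[C@]1(C)C(=NNS(=O)(=O)c3ccc(C)cc3)C=C2C(C)(C)CCC[C@]2(C)[C@@]12CC[C@@](CO)(C=C)O2
F4 | step 12 | (13S)-8α-acetoxy-9α,13-epoxy-5β-labda-6,14-dien-16-ol | CC(=O)O[C@]1(C)C=C[C@@H]2C(C)(C)CCC[C@]2(C)[C@@]12CC[C@@](CO)(C=C)O2
F5 | step 12 | (13S)-8α-acetoxy-6β,7β:9α,13-diepoxy-5β-labd-14-en-16-ol | CC(=O)O[C@]1(C)[C@H]3O[C@H]3[C@@H]2C(C)(C)CCC[C@]2(C)[C@@]12CC[C@@](CO)(C=C)O2
F6 | step 13 | (13R)-8α-acetoxy-9α,13:15,16-diepoxy-7β-hydroxy-14-phenylselanyl-5β-labdan-6-one (C14 undefined) | CC(=O)O[C@]1(C)[C@@H](O)C(=O)[C@@H]2C(C)(C)CCC[C@]2(C)[C@@]12CC[C@@]1(C([Se]c3ccccc3)COC1)O2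
F7 | step 13 | selenoxide of F6 | CC(=O)O[C@]1(C)[C@@H](O)C(=O)[C@@H]2C(C)(C)CCC[C@]2(C)[C@@]12CC[C@@]1(C([Se](=O)c3ccccc3)COC1)O2
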